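Remark on the chemistry: germacrane numbering is used for all ring compounds (ring C1–C10, lactone arm C11–C13, C14 on C10, C15 on C4). The target as drawn is read as 1R,2S,3S,6S,7R,8R,10S, a cis-fused 12,6-lactone with an anti-diepoxide. (Z)-1,2-Bis(trimethylstannyl)ethene is treated as not stocked and is made in step 16.

## Analysis of the target

The target is a germacranolide: a ten-membered carbocycle (C1–C10) cis-fused at C6/C7 to an α-methylene-γ-butyrolactone (C12–O–C6, C11=C13). The ring carries two oxiranes on four adjacent carbons, C1–C10 (trisubstituted, methyl C14 on C10) and C2–C3 (cis-disubstituted). Next to them stands the C4=C5 alkene with the hydroxymethyl group C15, and C8 bears the angelate. The seven stereocentres fall into two groups. C6, C7 and C8 are a contiguous triad in which H6 and H7 are cis, O6 and O8 are 1,3-syn and the C11 branch on C7 is anti to both oxygens. C1, C2, C3 and C10 are the oxirane carbons; in both oxiranes the ring carbons are cis, and the two oxygens lie on opposite faces. The methylene lactone is a Michael acceptor, the angelate isomerises readily to the tiglate, and both oxiranes are allylic or adjacent to one another and therefore labile to acid and nucleophiles. The difficulty is a medium ring with seven stereocentres, four of which cannot sensibly be addressed one at a time. The plan rests on the observation that C10, C1, C2 and C3 carry exactly the oxidation pattern of a ring-cis 1(10),2-diene beside C4=C5, so the whole oxirane array can be traced back to an all-ring-cis cyclodeca-1(10),2,4-triene.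

## Retrosynthetic reasoning

**36 to 35.** The C15 alcohol is taken back to the aldehyde. Nothing is cut. The gain is that the formyl group makes C4=C5 electron-poor during the oxidation that precedes it. The forward step must reduce one aldehyde in the presence of a methylene lactone, an enoate and two oxiranes, which a Luche-type 1,2-reduction does.

**35 to 33.** Four C–O bonds are cut and both oxiranes are returned to the C1=C10 and C2=C3 alkenes of triene 33. This removes two rings and four stereocentres without touching the skeleton, and it is the only disconnection that deals with all four oxirane carbons at once. The forward step has to oxidise the diene and leave C4=C5, C11=C13 and the angelate alone. It must deliver the first oxygen to the correct face of C1=C10 and the second anti to it (via 34).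

**33 to 28 and 31.** The ring is opened by cutting C1–C2 and C3–C4, which excises C2–C3 as the cis-distannylethene 31 and leaves the bis(alkenyl iodide) 28. A phosphonate olefination at C4=C5 was examined first and set aside for three reasons:
- The carbanion at C4 would be conjugated with the Z C2=C3 bond, so that geometry would no longer be secure.
- The carbanion would be a Michael donor towards the methylene lactone.
- It would leave C15 as an ester that cannot be taken to the aldehyde beside lactone and angelate.

Coupling of alkenyl partners by zerovalent palladium avoids all three problems. Each iodide is made early with fixed geometry, the cis C2=C3 bond arrives ready-made, and the heat-sensitive triene is formed last, at room temperature, with lactone, methylene, angelate and aldehyde already in place. The two couplings pass through 32.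

**28 to 27, 24 and 23.** These are functional-group changes on an intact skeleton: the C15 aldehyde comes from its diethyl acetal (27), the angelate from alcohol 24 and angelic acid 25 (via 26), and the alcohol from silyl ether 23. The angelate is put on before ring closure because its installation needs heat, which the triene would not tolerate.

**23 to 15 and 21.** The C6–C7 bond and the lactone C–O bond are cut, giving allylic bromide 15 and iodo-enal 21. One Barbier-type allylation then forms the C–C bond, the methylene group and, after lactonisation of 22, the lactone. It must set C6 and C7 cis to each other and in the right sense relative to C8. The (Z)-geometry of 15 and the stereocentre at C8 are expected to provide this.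

**15 to 12 and 13.** The C7–C11 bond is cut: Baylis–Hillman adduct 14 from aldehyde 12 and ethyl acrylate 13, followed by allylic transposition to the bromide. The carbinol centre of 14 is lost again, so only the alkene geometry of 15 matters.

**12 to 4 and 8.** The C8–C9 bond is cut. The only stereocentre that has to be bought is C8, and an auxiliary-controlled alkylation of glycolate imide 4 (from acid 1 and oxazolidinone 2, via 3 and enolate 9) with allylic bromide 8 sets it reliably. Alkylated imide 10 is taken through alcohol 11 to 12.

**8 to 5.** The trisubstituted C1=C10 alkene, with C9 and the future C2 cis, is traced through iodo-alcohol 7 to propargyl alcohol 5. Anti-carbomagnesiation (via 6) fixes this geometry at the very start, so it never depends on the ring closure.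

**21 to 16.** The iodo-enal goes back through iodo-alcohol 20 to alkynol 18 and to acetal 16 (via 17). Hydroxyl-directed trans-hydroalumination (via 19) puts the iodine on C4, cis to C6, which is the relationship the ring needs at C4=C5.

**31 to 29 and 30.** The C2–C3 unit comes from acetylene 29 and hexamethylditin 30 by syn addition of the Sn–Sn bond, which gives the cis isomer only.

## Alternatives that were turned down

**Alternative 1:** The C8–C9 bond is cut and C1 is joined to C6, which folds the carbocycle back into cyclohexenol A2. This six-membered carbinol carries a 2-alkoxyvinyl group on the carbinol carbon and an isopropenyl group on the neighbouring carbon. In the forward direction A2 is deprotonated with KH and 18-crown-6, and the alkoxide undergoes a charge-accelerated [3,3] shift. Protonation of the resulting C6 enolate gives dienone A1.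
- For it: a ring expansion replaces a macrocyclisation and runs near room temperature. The ring-cis C1=C10 bond and the C8 ether come out of one ordered transition state. On ring formation alone it is stronger than any closure of an open chain, the one used here included.
- Against it: A1 is far from the target. C7 is a bare CH2, so the C11–C13 unit must be attached beside the C6 ketone and C6 reduced, both with control, before the cis lactone exists. C2 and C3 arrive as a cis-diol acetonide, and a single displacement on such a diol would give the trans-oxirane, so the diol would have to be taken back to the alkene and epoxidised after all. The 1,10-oxirane is also still missing.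
- Comparison: the expansion secures the ring but leaves a long linear sequence of functional-group work on a medium ring. The chosen route completes lactone, methylene, angelate and aldehyde before the ring is closed and adds the oxiranes in one operation on 33.

**Alternative 2:** C1–C10 and C4–C5 are treated as two bonds of a cyclobutane. The ten-membered ring is then the perimeter of tricycle A3, which is taken apart into cyclohexenone A4 (C5 to C10, with C7 and C8 set) and cyclobutene ester A5 (C1 to C4 with both silyloxy groups). In the forward direction irradiation of A4 with A5 gives A3 by an enone [2+2] photocycloaddition. Cleavage of the central four-membered ring in the other sense then releases the C1=C10 and C4=C5 alkenes.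
- For it: two ring bonds are made from small cyclic pieces without high dilution, C7 and C8 are set on a six-membered ring, and C2 and C3 are oxygenated from the start. On the entropy of ring formation it is stronger than the chosen route.
- Against it: orientation and face selectivity of a photocycloaddition that must create two adjacent quaternary carbons (C10 and C4) are uncertain. The cycloreversion needs temperatures at which cyclodeca-1,5-dienes undergo Cope rearrangement, and the alkene geometry is dictated by the ring fusion rather than chosen. A3 has no C2=C3 bond, so the 2,3-oxirane would again have to be made from a protected diol. Three carbonyl groups (C6, C12, C15) must be told apart afterwards to build lactone, methylene and the C15 alcohol.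
- Comparison: the chosen route needs no step above room temperature once the ring exists and has two steps after ring closure instead of a long tail.

**Alternative 3:** Only C1–C2 is cut. The seco compound A7 holds the C1 alkenyl iodide and a (Z)-alkenylstannane at C2 in one molecule. Pd2(dba)3, AsPh3 and CuI close it to triene A6, which is identical with 33.
- For it: the coupling is neutral, keeps alkene geometry and tolerates lactone, angelate and aldehyde. It is the soundest of the three. On ring closure it is as strong as the adopted route, which closes the same ring with the same class of coupling.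
- Against it: as a plan for the target it ends at the triene. Both oxiranes and four stereocentres are still missing, so it cannot replace the late oxidation and only competes over how 33 is reached. A7 has to be built and purified as a stannyl dienal beside an iodide, and the most direct access to such a compound is the mono-coupling that the adopted route runs in the same flask (32).
- Comparison: the adopted route keeps the coupling but uses it twice, with 31 as a C2–C3 linchpin. This saves an isolation of a destannylation-prone intermediate and puts the weight of the plan on the oxidation, which this alternative leaves open.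

Key step: step 18

## Steps

Step 1
Reactants: 1 (tert-butyldimethylsilyloxy)acetic acid; 2 (S)-4-benzyl-1,3-oxazolidin-2-one
Product: 4 (4S)-4-benzyl-3-[(tert-butyldimethylsilyloxy)acetyl]-1,3-oxazolidin-2-one, via mixed pivalic anhydride 3 (not isolated)
Conditions: t-BuCOCl, Et3N, THF, −20 °C; then LiCl, 2, −20 → 20 °C
Reagents that add atoms: none
Why: N-acylation of the oxazolidinone by a mixed anhydride is the standard entry to Evans-type imides; attack goes to the less hindered glycolyl carbonyl.

Step 2
Reactants: 5 propargyl alcohol
Product: 7 (2Z)-3-iodo-2-methylprop-2-en-1-ol, via alkenylmagnesium alkoxide 6 (not isolated)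
Conditions: MeMgBr (2.5 equiv), CuI (10 mol%), THF, −10 → 20 °C; then I2, THF, −10 °C
Reagents that add atoms: methylmagnesium bromide C[Mg]Br; iodine II
Why: Copper-catalysed anti-carbomagnesiation of the propargylic alkoxide puts the methyl group (C14) on C10 and magnesium on C1 in a five-membered chelate; iodinolysis with retention gives the (Z)-iodide, so C9 and the future C2 are cis.

Step 3
Reactants: 7 (2Z)-3-iodo-2-methylprop-2-en-1-ol
Product: 8 (1Z)-3-bromo-1-iodo-2-methylprop-1-ene
Conditions: CBr4, PPh3, CH2Cl2, 0 °C
Reagents that add atoms: tetrabromomethane BrC(Br)(Br)Br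
Why: Appel bromination of a primary allylic alcohol under neutral conditions; the alkenyl iodide and its geometry are not touched.

Step 4
Reactants: 4 (4S)-4-benzyl-3-[(tert-butyldimethylsilyloxy)acetyl]-1,3-oxazolidin-2-one; 8 (1Z)-3-bromo-1-iodo-2-methylprop-1-ene
Product: 10 (4S)-4-benzyl-3-[(2R,4Z)-2-(tert-butyldimethylsilyloxy)-5-iodo-4-methylpent-4-enoyl]-1,3-oxazolidin-2-one, via sodium enolate 9 (not isolated)
Conditions: NaN(SiMe3)2, THF, −78 °C; then 8, −78 → −40 °C
Reagents that add atoms: none
Why: Evans alkylation: the chelated (Z)-enolate is alkylated by the reactive allylic bromide on the face away from the benzyl group, which should set C8 as R and forms C8–C9.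

Step 5
Reactants: 10 (4S)-4-benzyl-3-[(2R,4Z)-2-(tert-butyldimethylsilyloxy)-5-iodo-4-methylpent-4-enoyl]-1,3-oxazolidin-2-one
Product: 11 (2R,4Z)-2-(tert-butyldimethylsilyloxy)-5-iodo-4-methylpent-4-en-1-ol
Conditions: LiBH4, MeOH (1 equiv), Et2O, 0 °C
Reagents that add atoms: none
Why: Reductive removal of the auxiliary with borohydride gives the primary alcohol and leaves the alkenyl iodide and silyl ether intact; the reaction is kept cold and short to avoid silyl migration.

Step 6
Reactants: 11 (2R,4Z)-2-(tert-butyldimethylsilyloxy)-5-iodo-4-methylpent-4-en-1-ol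
Product: 12 (2R,4Z)-2-(tert-butyldimethylsilyloxy)-5-iodo-4-methylpent-4-enal
Conditions: Dess–Martin periodinane, NaHCO3, CH2Cl2, 0 → 20 °C
Reagents that add atoms: none
Why: Buffered Dess–Martin oxidation should give the α-silyloxy aldehyde without epimerisation at C8; the aldehyde is used crude.

Step 7
Reactants: 12 (2R,4Z)-2-(tert-butyldimethylsilyloxy)-5-iodo-4-methylpent-4-enal; 13 ethyl acrylate
Product: 14 ethyl (4R,6Z)-4-(tert-butyldimethylsilyloxy)-3-hydroxy-7-iodo-6-methyl-2-methylidenehept-6-enoate (both C3 epimers)
Conditions: 1,4-diazabicyclo[2.2.2]octane (1 equiv), 13 (neat, excess), 20 °C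
Reagents that add atoms: none
Why: Morita–Baylis–Hillman reaction attaches C11, C12 and C13 to C7; the configuration of the new carbinol does not matter because it is erased in step 8.

Step 8
Reactants: 14 ethyl (4R,6Z)-4-(tert-butyldimethylsilyloxy)-3-hydroxy-7-iodo-6-methyl-2-methylidenehept-6-enoate
Product: 15 ethyl (2Z,4R,6Z)-2-(bromomethyl)-4-(tert-butyldimethylsilyloxy)-7-iodo-6-methylhepta-2,6-dienoate
Conditions: N-bromosuccinimide, Me2S, CH2Cl2, 0 → 20 °C
Reagents that add atoms: N-bromosuccinimide O=C1CCC(=O)N1Br
Why: SN2' bromination of a Baylis–Hillman adduct through the alkoxysulfonium salt gives the thermodynamically preferred (Z)-2-(bromomethyl)enoate, in which C8 is cis to the CH2Br carbon.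

Step 9
Reactants: 16 3,3-diethoxyprop-1-yne
Product: 18 4,4-diethoxybut-2-yn-1-ol, via lithium acetylide 17 (not isolated)
Conditions: n-BuLi, THF, −78 °C; then (CH2O)n, −78 → 20 °C
Reagents that add atoms: formaldehyde (as paraformaldehyde) C=O
Why: Addition of a lithium acetylide to formaldehyde; the acetal is inert to the base.

Step 10
Reactants: 18 4,4-diethoxybut-2-yn-1-ol
Product: 20 (2Z)-4,4-diethoxy-3-iodobut-2-en-1-ol, via cyclic alkenylalanate 19 (not isolated)
Conditions: NaAlH2(OCH2CH2OMe)2, THF, 0 °C; EtOAc; then I2, THF, −78 → 0 °C
Reagents that add atoms: iodine II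
Why: Hydroxyl-directed trans-hydroalumination places aluminium on the distal alkyne carbon (C4) in a five-membered chelate; iodinolysis with retention gives the (Z)-iodide with iodine cis to C6.

Step 11
Reactants: 20 (2Z)-4,4-diethoxy-3-iodobut-2-en-1-ol
Product: 21 (2Z)-4,4-diethoxy-3-iodobut-2-enal
Conditions: MnO2, CH2Cl2, 20 °C, dark
Reagents that add atoms: none
Why: Allylic oxidation with manganese dioxide is neutral, so acetal, iodide and alkene geometry should survive; the aldehyde is used at once.

Step 12
Reactants: 15 ethyl (2Z,4R,6Z)-2-(bromomethyl)-4-(tert-butyldimethylsilyloxy)-7-iodo-6-methylhepta-2,6-dienoate; 21 (2Z)-4,4-diethoxy-3-iodobut-2-enal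
Product: 23 (4S,5R)-4-[(1R,3Z)-1-(tert-butyldimethylsilyloxy)-4-iodo-3-methylbut-3-en-1-yl]-5-[(1Z)-3,3-diethoxy-2-iodoprop-1-en-1-yl]-3-methylideneoxolan-2-one, via hydroxy ester 22 (not isolated)
Conditions: In powder, THF/H2O (1:1), 20 °C; then pyridinium p-toluenesulfonate (cat.), toluene, 40 °C
Reagents that add atoms: none
Why: Barbier-type allylation through a chair (Zimmerman–Traxler) transition state: the (Z)-bromide places C8 axial and the aldehyde substituent equatorial, which should give the syn adduct and, after lactonisation, the cis lactone at C6 and C7. Allylic strain holds H8 in the plane of the allyl unit, and the aldehyde should add anti to the C9 chain with the non-chelating silyl ether standing aside, which sets C7 anti to O8. An allylindium reagent is expected to add 1,2 to the enal and to leave both alkenyl iodides alone; the ethanol released matches the acetal, so exchange is harmless.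

Step 13
Reactants: 23 (4S,5R)-4-[(1R,3Z)-1-(tert-butyldimethylsilyloxy)-4-iodo-3-methylbut-3-en-1-yl]-5-[(1Z)-3,3-diethoxy-2-iodoprop-1-en-1-yl]-3-methylideneoxolan-2-one
Product: 24 (4R,5R)-5-[(1Z)-3,3-diethoxy-2-iodoprop-1-en-1-yl]-4-[(1R,3Z)-1-hydroxy-4-iodo-3-methylbut-3-en-1-yl]-3-methylideneoxolan-2-one
Conditions: HF·pyridine, pyridine, THF, 0 → 20 °C
Reagents that add atoms: none
Why: Buffered fluoride desilylation frees the C8 alcohol; the medium is neither basic enough to attack the methylene lactone nor wet and acidic enough to open the acetal.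

Step 14
Reactants: 24 (4R,5R)-5-[(1Z)-3,3-diethoxy-2-iodoprop-1-en-1-yl]-4-[(1R,3Z)-1-hydroxy-4-iodo-3-methylbut-3-en-1-yl]-3-methylideneoxolan-2-one; 25 angelic acid
Product: 27 (1R,3Z)-1-[(2R,3R)-2-[(1Z)-3,3-diethoxy-2-iodoprop-1-en-1-yl]-4-methylidene-5-oxooxolan-3-yl]-4-iodo-3-methylbut-3-en-1-yl (2Z)-2-methylbut-2-enoate, via mixed trichlorobenzoic anhydride 26 (not isolated)
Conditions: 25, 2,4,6-trichlorobenzoyl chloride, Et3N, toluene, 20 °C; then 24, toluene, 80 °C, no 4-(dimethylamino)pyridine
Reagents that add atoms: none
Why: Yamaguchi esterification; leaving out the nucleophilic catalyst avoids the addition–elimination pathway that turns angelates into tiglates. The step is placed before ring closure because the bis-iodide tolerates the heating that the triene would not.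

Step 15
Reactants: 27 (1R,3Z)-1-[(2R,3R)-2-[(1Z)-3,3-diethoxy-2-iodoprop-1-en-1-yl]-4-methylidene-5-oxooxolan-3-yl]-4-iodo-3-methylbut-3-en-1-yl (2Z)-2-methylbut-2-enoate
Product: 28 (1R,3Z)-4-iodo-1-[(2R,3R)-2-[(1Z)-2-iodo-3-oxoprop-1-en-1-yl]-4-methylidene-5-oxooxolan-3-yl]-3-methylbut-3-en-1-yl (2Z)-2-methylbut-2-enoate
Conditions: CF3CO2H/H2O (9:1), CH2Cl2, 0 °C
Reagents that add atoms: water O
Why: Acid hydrolysis of the acetal frees the C15 aldehyde and gives an α-iodo enal; lactone, angelate and both iodides are stable to brief aqueous acid.

Step 16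
Reactants: 29 acetylene; 30 hexamethylditin
Product: 31 (Z)-1,2-bis(trimethylstannyl)ethene
Conditions: Pd(PPh3)4 (cat.), 1,4-dioxane, 60 °C, sealed vessel
Reagents that add atoms: none
Why: Palladium-catalysed distannation of an alkyne is a syn addition of the Sn–Sn bond, so only the cis isomer is formed.

Step 17
Reactants: 28 (1R,3Z)-4-iodo-1-[(2R,3R)-2-[(1Z)-2-iodo-3-oxoprop-1-en-1-yl]-4-methylidene-5-oxooxolan-3-yl]-3-methylbut-3-en-1-yl (2Z)-2-methylbut-2-enoate; 31 (Z)-1,2-bis(trimethylstannyl)ethene
Product: 33 (6S,7R,8R)-8-angeloyloxy-15-oxogermacra-1(10)Z,2Z,4E,11(13)-tetraen-12,6-olide, via stannyl iodide 32 (not isolated)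
Conditions: Pd2(dba)3 (10 mol%), AsPh3, CuI, degassed DMF, 28 + 31 (1.05 equiv), 0 °C, 0.05 M; then dilution to 1 mM, 20 °C, dark
Reagents that add atoms: none
Why: Two Stille couplings with retention at all four sp2 carbons: the activated α-iodo enal should couple first and form C3–C4 (32), and the second, intramolecular coupling forms C1–C2 and closes the ten-membered ring. The cis C2=C3 bond is brought in by 31, and the neutral conditions at room temperature suit methylene lactone, angelate, aldehyde and the heat-sensitive triene.

Step 18
Reactants: 33 (6S,7R,8R)-8-angeloyloxy-15-oxogermacra-1(10)Z,2Z,4E,11(13)-tetraen-12,6-olide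
Product: 35 (1R,2S,3S,6S,7R,8R,10S)-8-angeloyloxy-1,10:2,3-diepoxy-15-oxogermacra-4E,11(13)-dien-12,6-olide, via monoepoxide 34 (not isolated)
Conditions: dimethyldioxirane (2.2 equiv, acetone solution), CH2Cl2, −40 → 0 °C
Reagents that add atoms: dimethyldioxirane CC1(C)OO1
Why: Dimethyldioxirane hands one oxygen atom to each alkene in a concerted, spiro-oriented [2+1] step, so each oxirane ring closes with both of its C–O bonds formed at once and syn. The closest known reaction type is the dioxirane or peracid epoxidation of conjugated dienes and medium-ring polyenes, which stops at the mono- and bis-epoxide. C1=C10 is trisubstituted and the most electron-rich alkene and should react first (34); C2=C3, twisted out of conjugation in the ring, should follow. C4=C5 carries the formyl group and C11=C13 and the angelate are acrylate-type alkenes, so all three are poor partners for an electrophilic oxidant; this is the chemoselectivity the step needs. C10 and C1 are set together by syn addition to the (Z)-alkene, and the face should be the outer one of the ring conformer that the cis-lactone (C6, C7) and the C8 ester impose. C2 and C3 are set together by syn addition to the cis-alkene, anti to the first oxirane, whose oxygen shields and repels the reagent on its own side. The low temperature keeps the triene from 6π-electrocyclisation and the aldehyde from oxidation.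

Step 19
Reactants: 35 (1R,2S,3S,6S,7R,8R,10S)-8-angeloyloxy-1,10:2,3-diepoxy-15-oxogermacra-4E,11(13)-dien-12,6-olide
Product: 36 (1R,2S,3S,6S,7R,8R,10S)-8-angeloyloxy-1,10:2,3-diepoxy-15-hydroxygermacra-4Z,11(13)-dien-12,6-olide (CNP0157626.1)
Conditions: NaBH4, CeCl3·7H2O, MeOH, −78 °C
Reagents that add atoms: none
Why: Luche reduction gives clean 1,2-reduction of the enal; at −78 °C with a slight excess of hydride the methylene lactone, the angelate and the oxiranes should not react, and no stereocentre is touched.

## Compound list

1 | (tert-butyldimethylsilyloxy)acetic acid | CC(C)(C)[Si](C)(C)OCC(=O)O | starting material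
2 | (S)-4-benzyl-1,3-oxazolidin-2-one | O=C1OC[C@H](Cc2ccccc2)N1 | starting material
3 | (tert-butyldimethylsilyloxy)acetic pivalic anhydride | CC(C)(C)C(=O)OC(=O)CO[Si](C)(C)C(C)(C)C | intermediate
4 | (4S)-4-benzyl-3-[(tert-butyldimethylsilyloxy)acetyl]-1,3-oxazolidin-2-one | CC(C)(C)[Si](C)(C)OCC(=O)N1[C@@H](Cc2ccccc2)COC1=O | intermediate
5 | propargyl alcohol | OCC#C | starting material
6 | bromomagnesium (2Z)-3-(bromomagnesio)-2-methylprop-2-en-1-olate | Br[Mg]OC/C(C)=C\[Mg]Br | intermediate
7 | (2Z)-3-iodo-2-methylprop-2-en-1-ol | OC/C(C)=C\I | intermediate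
8 | (1Z)-3-bromo-1-iodo-2-methylprop-1-ene | BrC/C(C)=C\I | intermediate
9 | sodium (Z)-enolate of imide 4 | [Na+].[O-]/C(=C\O[Si](C)(C)C(C)(C)C)N1[C@@H](Cc2ccccc2)COC1=O | intermediate
10 | (4S)-4-benzyl-3-[(2R,4Z)-2-(tert-butyldimethylsilyloxy)-5-iodo-4-methylpent-4-enoyl]-1,3-oxazolidin-2-one | I/C=C(C)\C[C@@H](O[Si](C)(C)C(C)(C)C)C(=O)N1[C@@H](Cc2ccccc2)COC1=O | intermediate
11 | (2R,4Z)-2-(tert-butyldimethylsilyloxy)-5-iodo-4-methylpent-4-en-1-ol | I/C=C(C)\C[C@@H](O[Si](C)(C)C(C)(C)C)CO | intermediate
12 | (2R,4Z)-2-(tert-butyldimethylsilyloxy)-5-iodo-4-methylpent-4-enal | I/C=C(C)\C[C@@H](O[Si](C)(C)C(C)(C)C)C=O | intermediate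
13 | ethyl acrylate | C=CC(=O)OCC | starting material
14 | ethyl (4R,6Z)-4-(tert-butyldimethylsilyloxy)-3-hydroxy-7-iodo-6-methyl-2-methylidenehept-6-enoate (C3 epimers) | CCOC(=O)C(=C)C(O)[C@H](O[Si](C)(C)C(C)(C)C)C/C(C)=C\I | intermediate
15 | ethyl (2Z,4R,6Z)-2-(bromomethyl)-4-(tert-butyldimethylsilyloxy)-7-iodo-6-methylhepta-2,6-dienoate | CCOC(=O)/C(CBr)=C/[C@H](O[Si](C)(C)C(C)(C)C)C/C(C)=C\I | intermediate
16 | 3,3-diethoxyprop-1-yne | C#CC(OCC)OCC | starting material
17 | (3,3-diethoxyprop-1-yn-1-yl)lithium | [Li]C#CC(OCC)OCC | intermediate
18 | 4,4-diethoxybut-2-yn-1-ol | OCC#CC(OCC)OCC | intermediate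
19 | sodium cyclic alkenylalanate (five-membered O–Al–C4=C5–C6 chelate, two 2-methoxyethoxy groups on aluminium) | CCOC(OCC)C1=CCO[Al-]1(OCCOC)OCCOC.[Na+] | intermediate
20 | (2Z)-4,4-diethoxy-3-iodobut-2-en-1-ol | OC/C=C(\I)C(OCC)OCC | intermediate
21 | (2Z)-4,4-diethoxy-3-iodobut-2-enal | O=C/C=C(\I)C(OCC)OCC | intermediate
22 | ethyl (3S,4R,5Z)-3-[(1R,3Z)-1-(tert-butyldimethylsilyloxy)-4-iodo-3-methylbut-3-en-1-yl]-7,7-diethoxy-4-hydroxy-6-iodo-2-methylidenehept-5-enoate | CCOC(=O)C(=C)[C@@H]([C@@H](O)/C=C(\I)C(OCC)OCC)[C@H](O[Si](C)(C)C(C)(C)C)C/C(C)=C\I | intermediate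
23 | (4S,5R)-4-[(1R,3Z)-1-(tert-butyldimethylsilyloxy)-4-iodo-3-methylbut-3-en-1-yl]-5-[(1Z)-3,3-diethoxy-2-iodoprop-1-en-1-yl]-3-methylideneoxolan-2-one | C=C1C(=O)O[C@@H](/C=C(\I)C(OCC)OCC)[C@H]1[C@H](O[Si](C)(C)C(C)(C)C)C/C(C)=C\I | intermediate
24 | (4R,5R)-5-[(1Z)-3,3-diethoxy-2-iodoprop-1-en-1-yl]-4-[(1R,3Z)-1-hydroxy-4-iodo-3-methylbut-3-en-1-yl]-3-methylideneoxolan-2-one | C=C1C(=O)O[C@@H](/C=C(\I)C(OCC)OCC)[C@H]1[C@H](O)C/C(C)=C\I | intermediate
25 | angelic acid, (2Z)-2-methylbut-2-enoic acid | C/C=C(/C)C(=O)O | starting material
26 | (2Z)-2-methylbut-2-enoic 2,4,6-trichlorobenzoic anhydride | C/C=C(/C)C(=O)OC(=O)c1c(Cl)cc(Cl)cc1Cl | intermediate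
27 | (1R,3Z)-1-[(2R,3R)-2-[(1Z)-3,3-diethoxy-2-iodoprop-1-en-1-yl]-4-methylidene-5-oxooxolan-3-yl]-4-iodo-3-methylbut-3-en-1-yl (2Z)-2-methylbut-2-enoate | C=C1C(=O)O[C@@H](/C=C(\I)C(OCC)OCC)[C@H]1[C@H](OC(=O)/C(C)=C\C)C/C(C)=C\I | intermediate
28 | (1R,3Z)-4-iodo-1-[(2R,3R)-2-[(1Z)-2-iodo-3-oxoprop-1-en-1-yl]-4-methylidene-5-oxooxolan-3-yl]-3-methylbut-3-en-1-yl (2Z)-2-methylbut-2-enoate | C=C1C(=O)O[C@@H](/C=C(\I)C=O)[C@H]1[C@H](OC(=O)/C(C)=C\C)C/C(C)=C\I | intermediate
29 | acetylene | C#C | starting material
30 | hexamethylditin | C[Sn](C)(C)[Sn](C)(C)C | starting material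
31 | (Z)-1,2-bis(trimethylstannyl)ethene | C[Sn](C)(C)/C=C\[Sn](C)(C)C | intermediate
32 | (1R,3Z)-1-[(2S,3R)-2-[(1E,3Z)-2-formyl-4-(trimethylstannyl)buta-1,3-dien-1-yl]-4-methylidene-5-oxooxolan-3-yl]-4-iodo-3-methylbut-3-en-1-yl (2Z)-2-methylbut-2-enoate | C=C1C(=O)O[C@@H](/C=C(/C=O)\C=C/[Sn](C)(C)C)[C@H]1[C@H](OC(=O)/C(C)=C\C)C/C(C)=C\I | intermediate
33 | (6S,7R,8R)-8-angeloyloxy-15-oxogermacra-1(10)Z,2Z,4E,11(13)-tetraen-12,6-olide (all-ring-cis triene lactone enal) | C=C1C(=O)O[C@H]2/C=C(/C=O)\C=C/C=C(C)\C[C@@H](OC(=O)/C(C)=C\C)[C@@H]12 | intermediate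
34 | (1R,6S,7R,8R,10S)-8-angeloyloxy-1,10-epoxy-15-oxogermacra-2Z,4E,11(13)-trien-12,6-olide | C=C1C(=O)O[C@H]2/C=C(/C=O)\C=C/[C@H]3O[C@@]3(C)C[C@@H](OC(=O)/C(C)=C\C)[C@@H]12 | intermediate
35 | (1R,2S,3S,6S,7R,8R,10S)-8-angeloyloxy-1,10:2,3-diepoxy-15-oxogermacra-4E,11(13)-dien-12,6-olide | C=C1C(=O)O[C@H]2/C=C(/C=O)[C@@H]3O[C@@H]3[C@H]3O[C@@]3(C)C[C@@H](OC(=O)/C(C)=C\C)[C@@H]12 | intermediate
36 | (1R,2S,3S,6S,7R,8R,10S)-8-angeloyloxy-1,10:2,3-diepoxy-15-hydroxygermacra-4Z,11(13)-dien-12,6-olide (CNP0157626.1) | C=C1C(=O)O[C@H]2/C=C(/CO)[C@@H]3O[C@@H]3[C@H]3O[C@@]3(C)C[C@@H](OC(=O)/C(C)=C\C)[C@@H]12 | target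

## Step count and least certain steps

Total step count: 19. Longest linear sequence: 14 steps from 5 (steps 2, 3, 4, 5, 6, 7, 8, 12, 13, 14, 15, 17, 18, 19).

**Step 18 (key step).** The most likely failures are oxygen delivery to the other face of C1=C10, or syn rather than anti delivery of the second oxygen, because the facial preference rests on the ring conformation alone. Lesser risks are oxidation of the formyl group and electrocyclisation of the triene before it is oxidised. The fallback builds the oxirane indirectly. It sets out from 33. N-Bromosuccinimide in wet THF forms the bromonium ion on the face the dioxirane prefers, and water opens it at C10 from the other side to give bromohydrin F1. Ag2O then closes F1 with inversion at C1, which puts the oxygen on the face that direct transfer does not reach and gives monoepoxide 34. One equivalent of the dioxirane then returns the route to 35. The same halohydrin detour can be used on C2=C3 of 34 if it is the second oxygen that goes to the wrong face.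

**Step 17.** The ring closure after the first coupling may be slow, which would let 32 couple with a second molecule or lose tin by protonation. Isomerisation of a Z alkene and ionisation of the allylic lactone C6–O bond by zerovalent palladium are further risks. The fallback replaces tin by an alkyne linchpin. It sets out from 28. Sonogashira coupling with ethynyltrimethylsilane (Pd(PPh3)2Cl2, CuI, i-Pr2NEt) at the α-iodo enal gives silylated enyne F2. Buffered fluoride frees terminal enyne F3. A second, intramolecular Sonogashira coupling at high dilution closes the ring to cyclic dienyne F4, which cannot electrocyclise. Reduction with zinc activated by Cu(OAc)2 and AgNO3 in aqueous methanol gives the cis C2=C3 bond and returns to 33.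

**Step 12.** The addition may show poor facial selectivity with respect to C8, so that the C6/C7 pair forms in the wrong sense, or erosion of the syn preference. Reductive loss of vinylic iodine from 21 and acetal hydrolysis in the aqueous medium are also possible. The fallback changes the control element from the substrate to a catalyst. From 15 and 21, a chromium-mediated allylation (CrCl2 generated from CrCl3 and Mn, Me3SiCl, a chiral bis(oxazoline) ligand), which does not touch alkenyl iodides in the absence of nickel, is followed by acid-promoted lactonisation to rejoin the route at 23. No new compound is formed (F0).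

**Step 7.** The reaction is slow with a hindered α-silyloxy aldehyde, and days under an amine invite enolisation of 12 with loss of configuration at C8, or silyl migration. The fallback uses a preformed nucleophile instead of amine catalysis. From 12, hydroalumination of ethyl propiolate with i-Bu2AlH in THF with hexamethylphosphoramide gives α-aluminoacrylate F5, which adds to 12 below 0 °C within hours and returns to 14.

**Step 14.** The angelate may isomerise to the tiglate during activation or heating, and acylation of the hindered C8 alcohol may be incomplete. The fallback builds the Z double bond on the ester. From 24, 2-[bis(2,2,2-trifluoroethoxy)phosphoryl]propanoic acid is attached with dicyclohexylcarbodiimide to give phosphonopropionate ester F6. Still–Gennari olefination with acetaldehyde (KN(SiMe3)2, 18-crown-6, THF, −78 °C) gives the (Z)-2-methylbut-2-enoate and returns to 27.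

## Further compounds

F1 | step 18 | (1S,6S,7R,8R,10S)-8-angeloyloxy-1-bromo-10-hydroxy-15-oxogermacra-2Z,4E,11(13)-trien-12,6-olide | C=C1C(=O)O[C@H]2/C=C(/C=O)\C=C/[C@H](Br)[C@](O)(C)C[C@@H](OC(=O)/C(C)=C\C)[C@@H]12
F2 | step 17 | 28 with the C4 iodine replaced by a (trimethylsilyl)ethynyl group (C4=C5 E, C1 iodide kept) | C=C1C(=O)O[C@@H](/C=C(/C=O)C#C[Si](C)(C)C)[C@H]1[C@H](OC(=O)/C(C)=C\C)C/C(C)=C\I
F3 | step 17 | terminal enyne from F2 (ethynyl group on C4, C1 iodide kept) | C=C1C(=O)O[C@@H](/C=C(/C=O)C#C)[C@H]1[C@H](OC(=O)/C(C)=C\C)C/C(C)=C\I
F4 | step 17 | (6S,7R,8R)-8-angeloyloxy-15-oxogermacra-1(10)Z,4E,11(13)-trien-2-yn-12,6-olide | C=C1C(=O)O[C@H]2/C=C(/C=O)C#C/C=C(C)\C[C@@H](OC(=O)/C(C)=C\C)[C@@H]12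
F0 | step 12 | none | none
F5 | step 7 | ethyl 2-(diisobutylalumanyl)prop-2-enoate | CCOC(=O)C(=C)[Al](CC(C)C)CC(C)C
F6 | step 14 | 2-[bis(2,2,2-trifluoroethoxy)phosphoryl]propanoate of alcohol 24 at C8 (both epimers at the phosphonate carbon) | C=C1C(=O)O[C@@H](/C=C(\I)C(OCC)OCC)[C@H]1[C@H](OC(=O)C(C)P(=O)(OCC(F)(F)F)OCC(F)(F)F)C/C(C)=C\I
A1 | alternative 1 | ten-membered dienone with C8 4-methoxybenzyl ether, C2,C3 acetonide and C15 silyl ether | O=C1C[C@H](OCc2ccc(OC)cc2)C/C(C)=C\[C@H]2OC(C)(C)O[C@H]2/C(CO[Si](C)(C)C(C)(C)C)=C\1
A2 | alternative 1 | 1-[2-(4-methoxybenzyloxy)ethenyl]-6-(prop-1-en-2-yl)cyclohex-2-en-1-ol with 4,5-O-isopropylidene and 3-(tert-butyldimethylsilyloxymethyl) groups (carbinol carbon, its neighbour and the enol ether geometry left open) | C=C(C)C1[C@H]2OC(C)(C)O[C@H]2C(CO[Si](C)(C)C(C)(C)C)=CC1(O)C=COCc1ccc(OC)cc1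
A3 | alternative 2 | cis-anti-cis tricyclic photoadduct | C[C@]12C[C@@H](O[Si](C)(C)C(C)(C)C)[C@@H](CC(=O)OC)C(=O)[C@H]1[C@]3(C(=O)OC)[C@H](O[Si](C)(C)C(C)(C)C)[C@@H](O[Si](C)(C)C(C)(C)C)[C@H]23
A4 | alternative 2 | methyl 2-[6-(tert-butyldimethylsilyloxy)-4-methyl-2-oxocyclohex-3-en-1-yl]acetate (C7 and C8 as in A3) | CC1=CC(=O)[C@H](CC(=O)OC)[C@H](O[Si](C)(C)C(C)(C)C)C1
A5 | alternative 2 | methyl 3,4-bis(tert-butyldimethylsilyloxy)cyclobut-1-ene-1-carboxylate (C2 and C3 as in A3) | COC(=O)C1=C[C@H](O[Si](C)(C)C(C)(C)C)[C@H]1O[Si](C)(C)C(C)(C)C
A6 | alternative 3 | all-ring-cis triene lactone enal with C8 angelate, identical with 33 | C=C1C(=O)O[C@H]2/C=C(/C=O)\C=C/C=C(C)\C[C@@H](OC(=O)/C(C)=C\C)[C@@H]12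
A7 | alternative 3 | seco compound with the C1 (Z)-alkenyl iodide and a (Z)-tributylstannyl group on C2 of the dienal, on the angeloylated lactone | C=C1C(=O)O[C@@H](/C=C(/C=O)\C=C/[Sn](CCCC)(CCCC)CCCC)[C@H]1[C@H](OC(=O)/C(C)=C\C)C/C(C)=C\I
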